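**Strategy.** The dihydropyran ring of the chromane is disconnected in a retro-oxa-Diels–Alder sense. O1, C8a, C4a and C4 are read as an ortho-quinone methide of a fully substituted orsellinate ring, and C3–C2 as the terminal 1,1-disubstituted alkene of (E)-2,6-dimethylhepta-1,3,5-triene. One chiral phosphoric acid-catalysed inverse-demand [4+2] cycloaddition forms the C3–C4 and O1–C2 bonds, closes the pyran ring, brings in the intact dienyl chain and sets the C2 quaternary stereocenter. It exploits the O1–C8a=C4a–C4 oxadiene hidden in the pyran ring and the pentadienyl-stabilised carbinol carbon C2. The precursors are a salicyl alcohol and a hydrocarbon triene; fluoride then unmasks the acid.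

Key step: step 6

Remarks on the chemistry (assumptions):
- Commercial 6-methylhepta-3,5-dien-2-one is taken as its (3E) isomer.
- The (R)-configured phosphoric acid is assumed to deliver the (2R)-chromane; its antipode is used if the opposite sense is found.
- Monocyclic arenes carry orsellinate numbering (C1 bears the carboxyl group, OH on C2 and C4, methyl on C6). Bicyclic compounds carry chromane numbering.

Step 1
Reactants: 1 (3E)-6-methylhepta-3,5-dien-2-one
Product: 2 (3E)-2,6-dimethylhepta-1,3,5-triene
Conditions: Ph3PCH3Br, KOtBu, Et2O, 0 °C to rt; pentane, silica plug; kept cold with BHT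
Reagents that add atoms: methyltriphenylphosphonium bromide, C[P+](c1ccccc1)(c1ccccc1)c1ccccc1.[Br-]
Why: Wittig olefination: the non-stabilised ylide adds only to the ketone carbonyl, converts C=O into C=CH2 and leaves the conjugated diene and its (E) geometry untouched; no stereocenter is formed.

Step 2
Reactants: 3 orsellinic acid (2,4-dihydroxy-6-methylbenzoic acid)
Product: 4 2-(trimethylsilyl)ethyl 2,4-dihydroxy-6-methylbenzoate
Conditions: Me3SiCH2CH2OH, PPh3, DIAD, THF, 0 °C to rt
Reagents that add atoms: 2-(trimethylsilyl)ethanol, C[Si](C)(C)CCO
Why: Mitsunobu esterification: the carboxylic acid is by far the most acidic pronucleophile and displaces the phosphonium-activated primary alcohol, so the phenols stay free, no acyl activation (hence no depside formation or decarboxylation) occurs, and a fluoride-labile ester replaces a hindered alkyl ester that would be hard to saponify.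

Step 3
Reactants: 4 2-(trimethylsilyl)ethyl 2,4-dihydroxy-6-methylbenzoate; 5 2-methylbut-3-en-2-ol
Product: 6 2-(trimethylsilyl)ethyl 2,4-dihydroxy-6-methyl-5-(3-methylbut-2-en-1-yl)benzoate
Conditions: BF3·OEt2 (0.3 equiv), 1,4-dioxane, 20 °C, stopped at partial conversion, 4 recycled
Reagents that add atoms: none
Why: Friedel–Crafts allylation (electrophilic aromatic substitution) with loss of water: the 1,1-dimethylallyl cation from 5 is attacked through its unhindered primary terminus to give the linear prenyl group, and C5 (ortho to the free 4-OH, para to the ester-chelated 2-OH) is expected to be preferred over C3, which lies between two oxygen substituents, as in acid-mediated prenylation of other 2,4-dihydroxyaryl carbonyl compounds.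

Step 4
Reactants: 6 2-(trimethylsilyl)ethyl 2,4-dihydroxy-6-methyl-5-(3-methylbut-2-en-1-yl)benzoate
Product: 7 2-(trimethylsilyl)ethyl 3-formyl-2,4-dihydroxy-6-methyl-5-(3-methylbut-2-en-1-yl)benzoate
Conditions: MgCl2, Et3N, (CH2O)n, MeCN, reflux; dilute HCl work-up
Reagents that add atoms: paraformaldehyde (as formaldehyde), C=O
Why: Casnati–Skattebøl ortho-formylation: the magnesium phenoxide delivers formaldehyde to the ortho carbon and a second formaldehyde oxidises the benzylic alkoxide by hydride transfer; C3 is the only unsubstituted ring carbon and is ortho to both hydroxyls, so the regiochemistry is unambiguous, and the ester and prenyl group are inert to the mild base.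

Step 5
Reactants: 7 2-(trimethylsilyl)ethyl 3-formyl-2,4-dihydroxy-6-methyl-5-(3-methylbut-2-en-1-yl)benzoate
Product: 8 2-(trimethylsilyl)ethyl 2,4-dihydroxy-3-(hydroxymethyl)-6-methyl-5-(3-methylbut-2-en-1-yl)benzoate
Conditions: NaBH4, THF/MeOH, 0 °C; pH 7 phosphate buffer work-up
Reagents that add atoms: none
Why: Borohydride reduction of the aryl aldehyde to the primary benzylic alcohol at 0 °C, where the hindered, hydrogen-bonded ester and the alkene are inert; the neutral work-up keeps the salicyl alcohol from ionising prematurely.

Step 6
Reactants: 8 2-(trimethylsilyl)ethyl 2,4-dihydroxy-3-(hydroxymethyl)-6-methyl-5-(3-methylbut-2-en-1-yl)benzoate; 2 (3E)-2,6-dimethylhepta-1,3,5-triene (3 equiv)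
Product: 10 2-(trimethylsilyl)ethyl (2R)-5-hydroxy-2,7-dimethyl-8-(3-methylbut-2-en-1-yl)-2-[(1E)-4-methylpenta-1,3-dien-1-yl]chromane-6-carboxylate, via ortho-quinone methide 9 (not isolated)
Conditions: (R)-TRIP [(R)-3,3'-bis(2,4,6-triisopropylphenyl)-1,1'-binaphthyl-2,2'-diyl hydrogen phosphate] (10 mol %), 5 Å MS, toluene, 0 °C to rt
Reagents that add atoms: none
Why: Proposed new method: the phosphoric acid dehydrates salicyl alcohol 8 (the water is taken up by the molecular sieves) to ortho-quinone methide 9, which stays hydrogen-bonded to the chiral phosphate through its ring carbonyl oxygen; the exocyclic methylene carbon of 9 (the future C4) is attacked by the unsubstituted CH2 terminus of triene 2 (the future C3) while the developing tertiary pentadienyl cation at the future C2 is captured by the quinone methide oxygen, so the C3–C4 and O1–C2 bonds form in one asynchronous event. The closest known reaction types are the chiral Brønsted acid-catalysed oxa-[4+2] cycloaddition of ortho-quinone methides generated in situ from ortho-hydroxybenzyl alcohols with styrenes and other electron-rich alkenes, and the thermal racemic hetero-Diels–Alder reaction of ortho-quinone methides with terpene polyenes; new here is the enantioselective use of an unstabilised CH2 methide with a purely hydrocarbon triene. The dihydropyran ring is closed by an intermolecular inverse-electron-demand hetero-Diels–Alder ([4+2]) cycloaddition in which 9 is the 1-oxadiene and the C1=C2 bond of 2 the two-carbon partner. The only new stereocenter, C2, is set under catalyst control, the face of the 1,1-disubstituted alkene (in the stepwise limit, of the contact ion pair) being selected inside the pocket formed by the 3,3'-aryl groups of the phosphate. The step needs site selectivity among the three alkenes of 2, Markovnikov orientation and ring closure through the oxygen para to the ester: attack at C1 of 2 is the only unhindered one and the only one that leads to a fully delocalised tertiary cation, whose collapse at C2 gives the six-membered ring, and the other hydroxyl is held in a hydrogen bond to the ester carbonyl so that the 4-oxo tautomer of 9 reacts. A weak acid, molecular sieves and low temperature are chosen so that the acid-labile tertiary dienylic aryl ether of 10 is not re-ionised, which would erode the enantiomeric purity.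

Step 7
Reactants: 10 2-(trimethylsilyl)ethyl (2R)-5-hydroxy-2,7-dimethyl-8-(3-methylbut-2-en-1-yl)-2-[(1E)-4-methylpenta-1,3-dien-1-yl]chromane-6-carboxylate
Product: 11 (2R)-5-hydroxy-2,7-dimethyl-8-(3-methylbut-2-en-1-yl)-2-[(1E)-4-methylpenta-1,3-dien-1-yl]chromane-6-carboxylic acid
Conditions: TBAF (3 equiv), THF, 0 °C to rt; cold dilute HCl to pH 3, EtOAc
Reagents that add atoms: none
Why: Fluoride-induced β-elimination (fragmentation) of the 2-(trimethylsilyl)ethyl ester: attack at silicon, remote from the hindered carbonyl, expels ethylene and the carboxylate under non-hydrolytic, non-acidic conditions, so the tertiary dienylic ether, the diene, the prenyl group and the C2 configuration should be preserved.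

**Compound list**

1 | (3E)-6-methylhepta-3,5-dien-2-one | CC(=O)/C=C/C=C(C)C | starting material
2 | (3E)-2,6-dimethylhepta-1,3,5-triene | C=C(C)/C=C/C=C(C)C | intermediate
3 | orsellinic acid (2,4-dihydroxy-6-methylbenzoic acid) | Cc1cc(O)cc(O)c1C(=O)O | starting material
4 | 2-(trimethylsilyl)ethyl 2,4-dihydroxy-6-methylbenzoate | Cc1cc(O)cc(O)c1C(=O)OCC[Si](C)(C)C | intermediate
5 | 2-methylbut-3-en-2-ol | CC(C)(O)C=C | starting material
6 | 2-(trimethylsilyl)ethyl 2,4-dihydroxy-6-methyl-5-(3-methylbut-2-en-1-yl)benzoate | Cc1c(CC=C(C)C)c(O)cc(O)c1C(=O)OCC[Si](C)(C)C | intermediate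
7 | 2-(trimethylsilyl)ethyl 3-formyl-2,4-dihydroxy-6-methyl-5-(3-methylbut-2-en-1-yl)benzoate | Cc1c(CC=C(C)C)c(O)c(C=O)c(O)c1C(=O)OCC[Si](C)(C)C | intermediate
8 | 2-(trimethylsilyl)ethyl 2,4-dihydroxy-3-(hydroxymethyl)-6-methyl-5-(3-methylbut-2-en-1-yl)benzoate | Cc1c(CC=C(C)C)c(O)c(CO)c(O)c1C(=O)OCC[Si](C)(C)C | intermediate
9 | ortho-quinone methide: 2-(trimethylsilyl)ethyl 2-hydroxy-6-methyl-3-methylidene-5-(3-methylbut-2-en-1-yl)-4-oxocyclohexa-1,5-diene-1-carboxylate | C=C1C(=O)C(CC=C(C)C)=C(C)C(C(=O)OCC[Si](C)(C)C)=C1O | intermediate (not isolated)
10 | 2-(trimethylsilyl)ethyl (2R)-5-hydroxy-2,7-dimethyl-8-(3-methylbut-2-en-1-yl)-2-[(1E)-4-methylpenta-1,3-dien-1-yl]chromane-6-carboxylate | CC(C)=C/C=C/[C@@]1(C)CCc2c(O)c(C(=O)OCC[Si](C)(C)C)c(C)c(CC=C(C)C)c2O1 | intermediate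
11 | (2R)-5-hydroxy-2,7-dimethyl-8-(3-methylbut-2-en-1-yl)-2-[(1E)-4-methylpenta-1,3-dien-1-yl]chromane-6-carboxylic acid | CC(C)=C/C=C/[C@@]1(C)CCc2c(O)c(C(=O)O)c(C)c(CC=C(C)C)c2O1 | target

**Step count.** Total: 7 steps. Longest linear sequence: 6 steps (3 to 11, steps 2 to 7); step 1 is a one-step branch that joins at step 6.

**Steps most likely to fail**

Step 6 (proposed new method). What may go wrong: insufficient enantiofacial discrimination with the small unstabilised methide, acid-induced re-ionisation of the tertiary dienylic ether with loss of enantiomeric purity, or cationic oligomerisation of the triene. The fallback uses known chemistry and sets out from 8 and 2. The uncatalysed thermal hetero-Diels–Alder reaction of the thermally generated quinone methide 9 (toluene, BHT, 150 °C, sealed vessel) should give the racemic chromane ester F1. Preparative chromatography on a chiral stationary phase (amylose tris(3,5-dimethylphenylcarbamate), hexane/2-propanol) then separates 10 from its (2S)-enantiomer F2, which is discarded. The route is rejoined at 10.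

Step 3. What may go wrong: attack at C3 or double allylation, O-allylation, acid-induced cyclisation of the new prenyl group onto the neighbouring hydroxyl, or partial loss of the silylethyl ester under the Lewis acid. The fallback sets out from 4. Electrophilic bromination (NBS, MeCN, 0 °C) at the position para to the chelated hydroxyl should give the 5-bromo ester F3. Suzuki–Miyaura coupling of F3 with 3-methylbut-2-enylboronic acid pinacol ester (Pd(OAc)2, a bulky biarylphosphine chosen for coupling at the unsubstituted allyl terminus, K3PO4, THF/H2O, 40 °C) then installs the linear prenyl group without acid. The route is rejoined at 6.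

Step 4. What may go wrong: sluggish attack of formaldehyde on the ester-deactivated, magnesium-chelated phenoxide, or, in the hydride step that follows, over-reduction through premature quinone methide formation. The fallback sets out from 6 and avoids the aldehyde oxidation level. Boronic acid-templated ortho-hydroxymethylation (PhB(OH)2, (CH2O)n, catalytic propionic acid, toluene, reflux with water removal) should give the cyclic boronate, benzodioxaborinine F4. Transesterification with propane-1,3-diol (THF, rt) releases the salicyl alcohol. The route is rejoined at 8, so that steps 4 and 5 are both replaced.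

**Further compounds**

F1 | step 6 | racemic 2-(trimethylsilyl)ethyl 5-hydroxy-2,7-dimethyl-8-(3-methylbut-2-en-1-yl)-2-[(1E)-4-methylpenta-1,3-dien-1-yl]chromane-6-carboxylate | CC(C)=C/C=C/C1(C)CCc2c(O)c(C(=O)OCC[Si](C)(C)C)c(C)c(CC=C(C)C)c2O1
F2 | step 6 | 2-(trimethylsilyl)ethyl (2S)-5-hydroxy-2,7-dimethyl-8-(3-methylbut-2-en-1-yl)-2-[(1E)-4-methylpenta-1,3-dien-1-yl]chromane-6-carboxylate | CC(C)=C/C=C/[C@]1(C)CCc2c(O)c(C(=O)OCC[Si](C)(C)C)c(C)c(CC=C(C)C)c2O1
F3 | step 3 | 2-(trimethylsilyl)ethyl 5-bromo-2,4-dihydroxy-6-methylbenzoate | Cc1c(Br)c(O)cc(O)c1C(=O)OCC[Si](C)(C)C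
F4 | step 4 | 2-(trimethylsilyl)ethyl 5-hydroxy-7-methyl-8-(3-methylbut-2-en-1-yl)-2-phenyl-4H-1,3,2-benzodioxaborinine-6-carboxylate | Cc1c(CC=C(C)C)c2OB(c3ccccc3)OCc2c(O)c1C(=O)OCC[Si](C)(C)C
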